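A small charge gives a small share of product: alder ends near a few percent of what you charged, while elm reaches 30.8%. Here are the flasks, the readings and the question.

| flask | substrate | reagent in the second phase | protic impurity | remark | time | volume of the second phase over the first |
|---|---|---|---|---|---|---|
| alder | 0.81 mM (fed, over 20 min) | 2.5 equiv | 2 mM | run made earlier |  |  |
| elm | 15 mM (fed, over 20 min) | 2.5 equiv | 2 mM | run made earlier |  |  |
| green | 0.60 mM (fed, over 20 min) | 2.50 equiv | 2.00 mM |  | 20 min | 1.0 |
| blue | 1.2 mM (fed, over 20 min) | 2.50 equiv | 2.00 mM |  | 20 min | 1.0 |
| grey | 2.5 mM (fed, over 20 min) | 2.50 equiv | 2.00 mM |  | 20 min | 1.0 |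
| violet | 5.0 mM (fed, over 20 min) | 2.50 equiv | 2.00 mM |  | 20 min | 1.0 |
| amber | 10 mM (fed, over 20 min) | 2.50 equiv | 2.00 mM |  | 20 min | 1.0 |

| alder: time / min | alder: product / % | elm: time / min | elm: product / % |
|---|---|---|---|
| 5.00 | 0.2 | 5.00 | 2.4 |
| 10.0 | 1.7 | 10.0 | 8.9 |
| 15.0 | 3.2 | 15.0 | 18.4 |
| 20.0 | 1.9 | 20.0 | 30.8 |

(readings scatter by 1 percentage point)

1. [product] (only what is free in solution, in the first phase) at the end for green, blue, grey, violet, amber, in this order
2. how that number moves from the first to the last of them (falls all the way / hardly changes / rises all the way / rises, then falls / falls, then rises)

- in the second phase: reagent in the second phase; everything else is in the first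
- charges count per volume of the first phase; a concentration in a rate is the amount of a species over the volume of its own phase; every rate counts per litre of the first phase
- the analysis behind the earlier runs scatters by 1 percentage point, standard deviation
- the earlier runs hold the two phases in the same ratio of volumes as the flask asked about
- a reading or a percentage of product counts all its forms, free or not
- the concentration of product that is asked is that of its free form alone
- "hardly changes" means that all values lie within two and a half points (for a concentration: within two and a half percent of the largest)
- percentages count the whole charge, also what has not yet gone in

In elm, product grows about as the square of time. That is what a pseudo-first-order step gives on a substrate fed at a steady rate: the substrate in the flask climbs in a straight line. The reagent comes at 2.5 equiv in both runs, so I take the rate as proportional to the charge as well, with κ a constant of the flask, and I integrate over the feed: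

rate of product at time t = κ · c(charge) · c(charge) · t / tf

c(product, free and bound) at tf = g · c(charge) · c(charge), with g = 0.5 · κ · tf

So g, the yield slope, is the end share of product per mM charged. Alder's last reading lies under the one before it, which is scatter, so I fit the curve through its four readings and get an end share of 2.99%. That reading gives

g = 0.0369 mM⁻¹

Elm's slope is lower, 0.0205 mM⁻¹, so the slope read from these two runs falls from alder to elm. The two slopes give a rough bracket and no firm limits, since alder's slope carries the scatter of its readings. For amber the rough bracket on the total runs from 2.05 mM to 3.69 mM. For green it runs from 0.00739 mM to about 0.0133 mM, and that top is softer still, since green stands below alder's charge.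

A reading counts free and bound together, so the runs do not split them. For the free form the same soft top stays and the floor drops to zero. I commit to that top and to a rise.

The forecast gives 0.009 mM up to 2.2 mM, rises all the way, and says “I take free ≈ total as an upper bound”, which places it inside the bracket for the total.

The flask gives 0.00710 mM, 0.0187 mM, 0.0471 mM, 0.106 mM and 0.236 mM, so it rises all the way.

    substrate + reagent in the reaction phase → product (k = 4.97 M⁻¹ min⁻¹)
    substrate + product ⇌ idle adduct, settled at all times (K = 1790 M⁻¹)
    reagent in the reaction phase ⇌ dormant form (K = 1.32, k = 0.0239 min⁻¹)
    reagent in the reaction phase ⇌ reagent in the second phase, rate k4*([reagent in the reaction phase] - [reagent in the second phase]/K4) per volume of the first phase (partition coefficient = 0.414, kL = 0.0207 min⁻¹)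
    reagent in the reaction phase + protic impurity → quenched reagent (k = 3.95 M⁻¹ min⁻¹)

In amber, product stands at 24.7% of the charge, free and bound together, with idle adduct at 44.7%, which counts twice, so nearly all of it is held. On grey, at 2.5 mM, the slope gives 0.231 mM free and bound together, and the free form there is 0.0471 mM, which is 20.4% of it.

(Readings and results stem from a simulated flask on assumed constants; scatter was added.)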